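## Retrosynthetic overview

1. Target 26 ⇒ Yamaguchi ester disconnection at O–C8: macrocyclic α'-hydroxy enone 19 plus (2S,3S)-epoxyangelic acid 24 (from angelic acid by Sharpless epoxidation).
2. 19 ⇒ enolate hydroxylation of Z,Z-dienone 17 (sets C8) ⇒ C9–C10 disconnection: intramolecular Nozaki–Hiyama–Kishi closure of iodo-aldehyde 15, then oxidation.
3. 15 ⇒ C6–C7 disconnection: chiral Brønsted-acid-catalysed allylboration/lactonisation of Z-enal 6 with ester-bearing allylboronate 12, which sets C6 and C7 and builds the cis-fused α-methylene lactone.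
4. 6 comes from neryl acetate (ozonolysis, Z-iodo-olefination); 12 from 3,3-diethoxypropan-1-ol and methyl acrylate (Baylis–Hillman, SN2' borylation).
5. Ring order: γ-lactone (step 9), then the ten-membered carbocycle (step 10); the side-chain epoxide is made separately and attached last.

Assumption: germacrane numbering is used in the text (lactone C6/C7, acyloxy C8, ketone C9); Baylis–Hillman adduct 10 and acetate 11 are racemates whose carbinol centre becomes sp2 in step 8; the sense of induction of (R)-TRIP in step 9 is taken from simple aldehyde allylborations (Re-face attack), and (S)-TRIP is used if it proves opposite.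

## Route

Step 1
Reactants: 1 neryl acetate
Product: 3 (2Z)-3-methyl-6-oxohex-2-en-1-yl acetate, via secondary ozonide 2 (not isolated)
Conditions: O3, CH2Cl2, Sudan Red 7B (end-point indicator), −78 °C; then Me2S, −78 °C → rt
Reagents that add atoms: ozone, [O-][O+]=O
Why: Chemoselective ozonolysis, because the isopropylidene alkene is more electron-rich than the alkene carrying the allylic acetate, so one equivalent of ozone cleaves only the distal double bond and the Z-trisubstituted alkene survives.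

Step 2
Reactants: 3 (2Z)-3-methyl-6-oxohex-2-en-1-yl acetate
Product: 4 (2Z,6Z)-7-iodo-3-methylocta-2,6-dien-1-yl acetate
Conditions: EtPPh3I, n-BuLi, THF, rt; I2, −78 °C; NaHMDS, −20 °C; then 3, −78 → −20 °C
Reagents that add atoms: ethyltriphenylphosphonium iodide, CC[P+](c1ccccc1)(c1ccccc1)c1ccccc1.[I-]; iodine, II
Why: Stork–Zhao-type Wittig olefination with the α-iodoethylidene ylide gives the trisubstituted vinyl iodide with iodine cis to the chain under kinetic control, which fixes the later C1=C10 Z geometry.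

Step 3
Reactants: 4 (2Z,6Z)-7-iodo-3-methylocta-2,6-dien-1-yl acetate
Product: 5 (2Z,6Z)-7-iodo-3-methylocta-2,6-dien-1-ol
Conditions: K2CO3 (cat.), MeOH, 0 °C → rt
Reagents that add atoms: none
Why: Base-catalysed transesterification (acetate methanolysis) frees the allylic alcohol without touching the vinyl iodide or either alkene geometry.

Step 4
Reactants: 5 (2Z,6Z)-7-iodo-3-methylocta-2,6-dien-1-ol
Product: 6 (2Z,6Z)-7-iodo-3-methylocta-2,6-dienal
Conditions: TEMPO (10 mol%), PhI(OAc)2, CH2Cl2, rt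
Reagents that add atoms: none
Why: TEMPO/oxoammonium oxidation of the allylic alcohol stops at the enal and, as with nerol to neral, does not isomerise the Z-enal.

Step 5
Reactants: 7 3,3-diethoxypropan-1-ol
Product: 8 3,3-diethoxypropanal
Conditions: IBX, EtOAc, 75 °C; filter, use crude
Reagents that add atoms: none
Why: IBX oxidation is neutral, so the acid-labile acetal and the elimination-prone β,β-dialkoxy aldehyde survive.

Step 6
Reactants: 8 3,3-diethoxypropanal; 9 methyl acrylate
Product: 10 methyl 5,5-diethoxy-3-hydroxy-2-methylidenepentanoate (racemate)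
Conditions: DABCO (0.5 equiv), neat in excess 9, rt, 3–5 d
Reagents that add atoms: none
Why: Morita–Baylis–Hillman reaction of an unhindered aliphatic aldehyde joins C7 to C11 and installs the 2-methylene ester; the racemic carbinol is erased in step 8.

Step 7
Reactants: 10 methyl 5,5-diethoxy-3-hydroxy-2-methylidenepentanoate (racemate)
Product: 11 methyl 3-acetoxy-5,5-diethoxy-2-methylidenepentanoate (racemate)
Conditions: Ac2O, DMAP (cat.), pyridine, 0 °C
Reagents that add atoms: acetic anhydride, CC(=O)OC(C)=O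
Why: DMAP-catalysed acetylation turns the hydroxyl into the allylic leaving group needed for SN2' borylation, and low temperature avoids acetate transposition.

Step 8
Reactants: 11 methyl 3-acetoxy-5,5-diethoxy-2-methylidenepentanoate (racemate)
Product: 12 methyl (2E)-5,5-diethoxy-2-[(4,4,5,5-tetramethyl-1,3,2-dioxaborolan-2-yl)methyl]pent-2-enoate
Conditions: B2pin2, Pd2(dba)3 (2.5 mol%), PhMe, 50 °C
Reagents that add atoms: bis(pinacolato)diboron, CC1(C)OB(OC1(C)C)B1OC(C)(C)C(C)(C)O1
Why: Pd-catalysed SN2' borylation of a Baylis–Hillman acetate via the π-allyl complex gives the enoate with the ester trans to the γ-substituent, so the chain is cis to CH2B (a Z-crotyl-type reagent).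

Step 9
Reactants: 6 (2Z,6Z)-7-iodo-3-methylocta-2,6-dienal; 12 methyl (2E)-5,5-diethoxy-2-[(4,4,5,5-tetramethyl-1,3,2-dioxaborolan-2-yl)methyl]pent-2-enoate
Product: 15 2-[(2S,3S)-2-[(1Z,5Z)-6-iodo-2-methylhepta-1,5-dien-1-yl]-4-methylidene-5-oxooxolan-3-yl]acetaldehyde, via pinacol borate 13 (not isolated), via lactone acetal 14 (not isolated)
Conditions: (R)-TRIP phosphoric acid (10 mol%), 4 Å MS, PhMe, −10 °C → rt; then p-TsOH·H2O (cat.), THF/H2O, rt
Reagents that add atoms: water, O
Why: Proposed new method: enantioselective chiral-phosphoric-acid-catalysed allylboration with an ester-deactivated γ-substituted 2-(alkoxycarbonyl)allyl pinacolboronate and in-flask lactonisation, in which the P–OH hydrogen-bonds a boronate oxygen and P=O binds the formyl H so that the closed chair transition state places the γ-substituent cis to CH2B axial (6,7-syn adduct, hence cis-lactone) and the 3,3'-aryl groups leave the Re face of the enal open (6S, then 7S), the closest known reactions being phosphoric-acid-catalysed allyl- and crotylboration with unfunctionalised pinacol boronates and the achiral thermal or acid-promoted lactonising allylboration of 2-alkoxycarbonyl allylboronates.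

Step 10
Reactants: 15 2-[(2S,3S)-2-[(1Z,5Z)-6-iodo-2-methylhepta-1,5-dien-1-yl]-4-methylidene-5-oxooxolan-3-yl]acetaldehyde
Product: 16 (3aS,6Z,10Z,11aS)-5-hydroxy-6,10-dimethyl-3-methylidene-3a,4,5,8,9,11a-hexahydrocyclodeca[b]furan-2(3H)-one (both C5 epimers)
Conditions: CrCl2 (8 equiv), NiCl2 (2 mol%), DMSO/THF, 2 mM (syringe pump), rt
Reagents that add atoms: none
Why: Intramolecular Nozaki–Hiyama–Kishi coupling adds the alkenylchromium to the aldehyde with retention of the Z geometry and tolerates the lactone and enoate, while the cis-lactone holds the chain ends close for ten-membered ring closure.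

Step 11
Reactants: 16 (3aS,6Z,10Z,11aS)-5-hydroxy-6,10-dimethyl-3-methylidene-3a,4,5,8,9,11a-hexahydrocyclodeca[b]furan-2(3H)-one (both C5 epimers)
Product: 17 (3aS,6Z,10Z,11aS)-6,10-dimethyl-3-methylidene-3a,4,8,9-tetrahydrocyclodeca[b]furan-2,5(3H,11aH)-dione
Conditions: Dess–Martin periodinane, CH2Cl2, 0 °C → rt
Reagents that add atoms: none
Why: Dess–Martin oxidation of the allylic alcohol gives the Z-enone under neutral conditions and converges both C9 epimers.

Step 12
Reactants: 17 (3aS,6Z,10Z,11aS)-6,10-dimethyl-3-methylidene-3a,4,8,9-tetrahydrocyclodeca[b]furan-2,5(3H,11aH)-dione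
Product: 19 (3aR,4R,6Z,10Z,11aS)-4-hydroxy-6,10-dimethyl-3-methylidene-3a,4,8,9-tetrahydrocyclodeca[b]furan-2,5(3H,11aH)-dione, via potassium enolate 18 (not isolated)
Conditions: KHMDS, THF, −78 °C; (±)-trans-2-(phenylsulfonyl)-3-phenyloxaziridine, −78 °C; AcOH quench
Reagents that add atoms: 2-(phenylsulfonyl)-3-phenyloxaziridine, O=S(=O)(c1ccccc1)N1OC1c1ccccc1
Why: Kinetic α'-deprotonation of the enone and Davis oxaziridine hydroxylation of the cross-conjugated enolate, with oxygen expected on the face anti to the cis-fused lactone (anti to the C7–C11 bond), which gives the 8R alcohol.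

Step 13
Reactants: 20 angelic acid
Product: 21 (2Z)-2-methylbut-2-en-1-ol
Conditions: LiAlH4, Et2O, 0 °C → rt
Reagents that add atoms: none
Why: Hydride 1,2-reduction of the alkyl-substituted unsaturated acid gives the allylic alcohol with the Z geometry intact.

Step 14
Reactants: 21 (2Z)-2-methylbut-2-en-1-ol
Product: 22 [(2R,3S)-2,3-dimethyloxiran-2-yl]methanol
Conditions: Ti(OiPr)4 (10 mol%), D-(−)-diethyl tartrate (12 mol%), t-BuOOH, 4 Å MS, CH2Cl2, −20 °C
Reagents that add atoms: tert-butyl hydroperoxide, CC(C)(C)OO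
Why: Sharpless asymmetric epoxidation, in which the D-(−)-tartrate titanium catalyst delivers oxygen to the alkene face that gives the 2R,3S epoxide and the concerted syn transfer keeps CH2OH and the C3 methyl cis.

Step 15
Reactants: 22 [(2R,3S)-2,3-dimethyloxiran-2-yl]methanol
Product: 24 (2S,3S)-2,3-dimethyloxirane-2-carboxylic acid, via epoxy aldehyde 23 (not isolated)
Conditions: RuCl3·xH2O (2 mol%), NaIO4, CCl4/MeCN/H2O, 0 °C → rt
Reagents that add atoms: water, O
Why: Sharpless RuO4-catalysed oxidation takes the primary alcohol through the aldehyde hydrate to the glycidic acid without touching the epoxide stereocentres (the C2 descriptor changes only because of CIP priorities).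

Step 16
Reactants: 24 (2S,3S)-2,3-dimethyloxirane-2-carboxylic acid; 19 (3aR,4R,6Z,10Z,11aS)-4-hydroxy-6,10-dimethyl-3-methylidene-3a,4,8,9-tetrahydrocyclodeca[b]furan-2,5(3H,11aH)-dione
Product: 26 (3aS,4R,6Z,10Z,11aS)-6,10-dimethyl-3-methylidene-2,5-dioxo-2,3,3a,4,5,8,9,11a-octahydrocyclodeca[b]furan-4-yl (2S,3S)-2,3-dimethyloxirane-2-carboxylate, via mixed anhydride 25 (not isolated)
Conditions: 2,4,6-Cl3C6H2COCl, Et3N, THF, rt; then 19, DMAP, PhMe, 0 °C → rt
Reagents that add atoms: none
Why: Yamaguchi esterification acylates the hindered secondary α-hydroxy ketone through the mixed anhydride and DMAP acyl transfer, with retention at C8 and no isomerisation of the epoxy acid.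

## Compound list

1 | neryl acetate [(2Z)-3,7-dimethylocta-2,6-dien-1-yl acetate] | CC(=O)OC/C=C(/C)CCC=C(C)C | starting material
2 | secondary ozonide of 1 [(2Z)-5-(5,5-dimethyl-1,2,4-trioxolan-3-yl)-3-methylpent-2-en-1-yl acetate] | CC(=O)OC/C=C(/C)CCC1OOC(C)(C)O1 | intermediate
3 | (2Z)-3-methyl-6-oxohex-2-en-1-yl acetate | CC(=O)OC/C=C(/C)CCC=O | intermediate
4 | (2Z,6Z)-7-iodo-3-methylocta-2,6-dien-1-yl acetate | CC(=O)OC/C=C(/C)CC/C=C(/C)I | intermediate
5 | (2Z,6Z)-7-iodo-3-methylocta-2,6-dien-1-ol | OC/C=C(/C)CC/C=C(/C)I | intermediate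
6 | (2Z,6Z)-7-iodo-3-methylocta-2,6-dienal | O=C/C=C(/C)CC/C=C(/C)I | intermediate
7 | 3,3-diethoxypropan-1-ol | CCOC(CCO)OCC | starting material
8 | 3,3-diethoxypropanal | CCOC(CC=O)OCC | intermediate
9 | methyl acrylate | C=CC(=O)OC | starting material
10 | methyl 5,5-diethoxy-3-hydroxy-2-methylidenepentanoate (racemate) | CCOC(CC(O)C(=C)C(=O)OC)OCC | intermediate
11 | methyl 3-acetoxy-5,5-diethoxy-2-methylidenepentanoate (racemate) | CCOC(CC(OC(C)=O)C(=C)C(=O)OC)OCC | intermediate
12 | methyl (2E)-5,5-diethoxy-2-[(4,4,5,5-tetramethyl-1,3,2-dioxaborolan-2-yl)methyl]pent-2-enoate (CH2B cis to the C4 chain) | COC(=O)/C(CB1OC(C)(C)C(C)(C)O1)=C/CC(OCC)OCC | intermediate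
13 | methyl (3S,4S,5Z,9Z)-3-(2,2-diethoxyethyl)-10-iodo-6-methyl-2-methylidene-4-[(4,4,5,5-tetramethyl-1,3,2-dioxaborolan-2-yl)oxy]undeca-5,9-dienoate (3,4-syn pinacol borate) | C=C(C(=O)OC)[C@H](CC(OCC)OCC)[C@@H](OB1OC(C)(C)C(C)(C)O1)/C=C(/C)CC/C=C(/C)I | intermediate
14 | (4S,5S)-4-(2,2-diethoxyethyl)-5-[(1Z,5Z)-6-iodo-2-methylhepta-1,5-dien-1-yl]-3-methylideneoxolan-2-one (4,5-cis) | C=C1C(=O)O[C@@H](/C=C(/C)CC/C=C(/C)I)[C@H]1CC(OCC)OCC | intermediate
15 | 2-[(2S,3S)-2-[(1Z,5Z)-6-iodo-2-methylhepta-1,5-dien-1-yl]-4-methylidene-5-oxooxolan-3-yl]acetaldehyde (2,3-cis) | C=C1C(=O)O[C@@H](/C=C(/C)CC/C=C(/C)I)[C@H]1CC=O | intermediate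
16 | (3aS,6Z,10Z,11aS)-5-hydroxy-6,10-dimethyl-3-methylidene-3a,4,5,8,9,11a-hexahydrocyclodeca[b]furan-2(3H)-one (both C5 epimers; cis-fused) | C=C1C(=O)O[C@H]2/C=C(/C)CC/C=C(/C)C(O)C[C@@H]12 | intermediate
17 | (3aS,6Z,10Z,11aS)-6,10-dimethyl-3-methylidene-3a,4,8,9-tetrahydrocyclodeca[b]furan-2,5(3H,11aH)-dione | C=C1C(=O)O[C@H]2/C=C(/C)CC/C=C(/C)C(=O)C[C@@H]12 | intermediate
18 | potassium (3aS,6Z,10Z,11aS)-6,10-dimethyl-3-methylidene-2-oxo-2,3,3a,8,9,11a-hexahydrocyclodeca[b]furan-5-olate (α'-enolate of 17) | C=C1C(=O)O[C@H]2/C=C(/C)CC/C=C(/C)C([O-])=C[C@@H]12.[K+] | intermediate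
19 | (3aR,4R,6Z,10Z,11aS)-4-hydroxy-6,10-dimethyl-3-methylidene-3a,4,8,9-tetrahydrocyclodeca[b]furan-2,5(3H,11aH)-dione (OH anti to the lactone carbon on C3a) | C=C1C(=O)O[C@H]2/C=C(/C)CC/C=C(/C)C(=O)[C@H](O)[C@@H]12 | intermediate
20 | angelic acid [(2Z)-2-methylbut-2-enoic acid] | C/C=C(/C)C(=O)O | starting material
21 | (2Z)-2-methylbut-2-en-1-ol | C/C=C(/C)CO | intermediate
22 | [(2R,3S)-2,3-dimethyloxiran-2-yl]methanol | OC[C@@]1(C)O[C@H]1C | intermediate
23 | (2S,3S)-2,3-dimethyloxirane-2-carbaldehyde | O=C[C@@]1(C)O[C@H]1C | intermediate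
24 | (2S,3S)-2,3-dimethyloxirane-2-carboxylic acid | OC(=O)[C@@]1(C)O[C@H]1C | intermediate
25 | (2S,3S)-2,3-dimethyloxirane-2-carboxylic 2,4,6-trichlorobenzoic anhydride | O=C(OC(=O)c1c(Cl)cc(Cl)cc1Cl)[C@@]1(C)O[C@H]1C | intermediate
26 | (3aS,4R,6Z,10Z,11aS)-6,10-dimethyl-3-methylidene-2,5-dioxo-2,3,3a,4,5,8,9,11a-octahydrocyclodeca[b]furan-4-yl (2S,3S)-2,3-dimethyloxirane-2-carboxylate | C=C1C(=O)O[C@H]2/C=C(/C)CC/C=C(/C)C(=O)[C@H](OC(=O)[C@@]3(C)O[C@H]3C)[C@@H]12 | target

## Step count and risks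

Total steps: 16. Longest linear sequence: 9 (steps 1–4, 9–12, 16; the boronate branch, steps 5–8, is equally long).

The three steps most likely to fail:

**Step 9 (proposed new step).** The ester-deactivated boronate may react too slowly under a phosphoric acid, or acid-induced borotropic or allylic ionisation may erode the syn selectivity and ee. The fallback uses known chemistry, sets out from 12 and comes back at 14. The ester of 12 is reduced with DIBAL-H (CH2Cl2, −78 °C) to (2E)-5,5-diethoxy-2-[(4,4,5,5-tetramethyl-1,3,2-dioxaborolan-2-yl)methyl]pent-2-en-1-ol F1. This is silylated (TBSCl, imidazole) to tert-butyl{[(2E)-5,5-diethoxy-2-[(4,4,5,5-tetramethyl-1,3,2-dioxaborolan-2-yl)methyl]pent-2-en-1-yl]oxy}dimethylsilane F2, an electronically normal γ-substituted allyl pinacolboronate of the kind for which phosphoric-acid-catalysed allylboration is established. Reaction of F2 with 6 under (R)-TRIP gives the syn homoallylic alcohol (3S,4S,5Z,9Z)-2-{[(tert-butyldimethylsilyl)oxy]methyl}-3-(2,2-diethoxyethyl)-10-iodo-6-methylundeca-1,5,9-trien-4-ol F3. TBAF gives (3S,4S,5Z,9Z)-3-(2,2-diethoxyethyl)-10-iodo-6-methyl-2-methylideneundeca-5,9-diene-1,4-diol F4. TEMPO/PhI(OAc)2 oxidises the primary allylic alcohol selectively and takes the lactol on to lactone 14, which p-TsOH in THF/H2O hydrolyses to 15. This costs four extra operations.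

**Step 10.** Closing a ten-membered ring containing two Z-alkenes by Ni/Cr coupling may give oligomers or reduced (de-iodinated) material. The fallback changes the ring-closing reaction to an intramolecular acyl-Stille coupling, sets out from 15 and comes back at 17, which also removes step 11. Hexamethylditin and Pd(PPh3)4 convert the vinyl iodide into 2-[(2S,3S)-4-methylidene-2-[(1Z,5Z)-2-methyl-6-(trimethylstannyl)hepta-1,5-dien-1-yl]-5-oxooxolan-3-yl]acetaldehyde F5. Pinnick oxidation (NaClO2, NaH2PO4, 2-methylbut-2-ene) gives 2-[(2S,3S)-4-methylidene-2-[(1Z,5Z)-2-methyl-6-(trimethylstannyl)hepta-1,5-dien-1-yl]-5-oxooxolan-3-yl]acetic acid F6. Ghosez's reagent (1-chloro-N,N,2-trimethylprop-1-en-1-amine) gives under neutral conditions 2-[(2S,3S)-4-methylidene-2-[(1Z,5Z)-2-methyl-6-(trimethylstannyl)hepta-1,5-dien-1-yl]-5-oxooxolan-3-yl]acetyl chloride F7. Pd2(dba)3/tri(2-furyl)phosphine at high dilution then closes F7 directly to enone 17 with retention of the alkene geometry.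

**Step 12.** The facial selectivity of the macrocyclic enolate is a prediction, not a certainty, and the C8 epimer may be the main product. The fallback changes the C8–O bond-forming logic from acylation with retention to substitution with inversion, sets out from 17 and comes back at 26. If step 12 delivers mainly (3aR,4S,6Z,10Z,11aS)-4-hydroxy-6,10-dimethyl-3-methylidene-3a,4,8,9-tetrahydrocyclodeca[b]furan-2,5(3H,11aH)-dione F8, it is esterified with acid 24 under Mitsunobu conditions (PPh3, DIAD, PhMe, 0 °C). SN2 displacement at the carbon α to the ketone inverts C8 and gives 26 directly in place of step 16, so either epimer of the hydroxy ketone can be carried to the target.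

Further compounds

F1 | step 9 | (2E)-5,5-diethoxy-2-[(4,4,5,5-tetramethyl-1,3,2-dioxaborolan-2-yl)methyl]pent-2-en-1-ol | OC/C(CB1OC(C)(C)C(C)(C)O1)=C/CC(OCC)OCC
F2 | step 9 | tert-butyl{[(2E)-5,5-diethoxy-2-[(4,4,5,5-tetramethyl-1,3,2-dioxaborolan-2-yl)methyl]pent-2-en-1-yl]oxy}dimethylsilane | CC(C)(C)[Si](C)(C)OC/C(CB1OC(C)(C)C(C)(C)O1)=C/CC(OCC)OCC
F3 | step 9 | (3S,4S,5Z,9Z)-2-{[(tert-butyldimethylsilyl)oxy]methyl}-3-(2,2-diethoxyethyl)-10-iodo-6-methylundeca-1,5,9-trien-4-ol | C=C(CO[Si](C)(C)C(C)(C)C)[C@H](CC(OCC)OCC)[C@@H](O)/C=C(/C)CC/C=C(/C)I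
F4 | step 9 | (3S,4S,5Z,9Z)-3-(2,2-diethoxyethyl)-10-iodo-6-methyl-2-methylideneundeca-5,9-diene-1,4-diol | C=C(CO)[C@H](CC(OCC)OCC)[C@@H](O)/C=C(/C)CC/C=C(/C)I
F5 | step 10 | 2-[(2S,3S)-4-methylidene-2-[(1Z,5Z)-2-methyl-6-(trimethylstannyl)hepta-1,5-dien-1-yl]-5-oxooxolan-3-yl]acetaldehyde | C=C1C(=O)O[C@@H](/C=C(/C)CC/C=C(/C)[Sn](C)(C)C)[C@H]1CC=O
F6 | step 10 | 2-[(2S,3S)-4-methylidene-2-[(1Z,5Z)-2-methyl-6-(trimethylstannyl)hepta-1,5-dien-1-yl]-5-oxooxolan-3-yl]acetic acid | C=C1C(=O)O[C@@H](/C=C(/C)CC/C=C(/C)[Sn](C)(C)C)[C@H]1CC(=O)O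
F7 | step 10 | 2-[(2S,3S)-4-methylidene-2-[(1Z,5Z)-2-methyl-6-(trimethylstannyl)hepta-1,5-dien-1-yl]-5-oxooxolan-3-yl]acetyl chloride | C=C1C(=O)O[C@@H](/C=C(/C)CC/C=C(/C)[Sn](C)(C)C)[C@H]1CC(=O)Cl
F8 | step 12 | (3aR,4S,6Z,10Z,11aS)-4-hydroxy-6,10-dimethyl-3-methylidene-3a,4,8,9-tetrahydrocyclodeca[b]furan-2,5(3H,11aH)-dione | C=C1C(=O)O[C@H]2/C=C(/C)CC/C=C(/C)C(=O)[C@@H](O)[C@@H]12
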